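(The numbers in the tables are calculated with made-up constants, noise included.)

Count the L first. This flask holds J, Q and L with a little G, and the ash run is the same flask followed for its first 50.0 s.

common to all: J 0.0050 M; G 0.12 mM

| run | L | Q | remark | time |
|---|---|---|---|---|
| ash | 10 mM | 5 mM | the very flask that is asked about, followed so far |  |
| flask | 10.0 mM | 5.00 mM |  | 4.0 min |

ash run (percent of the J charged)

| time / s | E / % | J / % |
|---|---|---|
| 10.0 | 10 | 93 |
| 15.0 | 12 | 86 |
| 25.0 | 19 | 83 |
| 30.0 | 20 | 82 |
| 40.0 | 27 | 77 |
| 50.0 | 31 | 71 |

(readings scatter by 2 percentage points)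

- amount of E in percent of the J charged, at 25 s, 80 s and 4.0 min

Over G, J takes one L to give E, and Q takes one L to give X. J can also take G away as Z, but G is charged far thinner than J. Call L charged per J and Q charged together the L cover 1.00. At that cover, expect [L] = [J] + [Q] + [Z] throughout this flask, with [Z] no larger than the G charged.

Now my own reckoning. Leave Z out and let Q fall in step with J at first, so [L] = 2[J]. With G held steady and the rate following [J] times [L], the ratio of E made to J left then climbs in a straight line. The ash reading of 31 % at 50.0 s gives a slope of 0.00899 s⁻¹, and that reading carries its scatter. So I expect E at 18.4 % at 25 s. From 50.0 s on, crudely take [Q] as nil, so [L] = [J] and the slope drops to half. That gives 36.9 % at 80 s and 56.6 % at 4.0 min.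

The forecast says 18.5 %, 42 % and 66 %, and its late value rests on this: “Slow catalyst poisoning or faster Q competition would lower the late values”. My last figure stands lower than the forecast's.

The flask gives 17.6 %, 36.2 % and 56.0 %, so the last point falls 10 percentage points below the forecast.

    J + G → Z (k = 0.646 M⁻¹ s⁻¹)
    Q + L + G → G + X (k = 23900 M⁻² s⁻¹)
    J + L + G → G + E (k = 8100 M⁻² s⁻¹)

Hold the cover of 1.00 against this flask. At 4.00 min, J, Q and Z together come to 2.64 mM, and L left is 2.64 mM. At 40.0 min, J, Q and Z together come to 0.993 mM, against L at 0.993 mM. The shrinking L and the time given act together to hold E at 56.0 %: the same run with L kept from shrinking gives 84.5 %, and left for 40.0 min it reaches 80.8 %.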